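# Proposed total synthesis of cudraphenone D by pyrone-to-phloroglucinol folding

Assumption: compounds 1, 2, 4 and 6 are bought. Compounds 8 and 11 each hold one stereocentre that forms racemic and is destroyed before the target. The target 12 is achiral.

## Analysis of the target

Cudraphenone D (12) is an achiral benzophenone, C23H26O5, with two benzene rings joined through one ketone carbon. Ring A carries three neighbouring substituents: the ketone at C1, a 3-methylbut-2-enyl (prenyl) group at C2 and a hydroxyl at C3. The prenyl group therefore sits in the most crowded position, between acyl and OH. Ring B is an acylphloroglucinol: ketone at C1, hydroxyls at C2, C4 and C6, one prenyl group at C3, hydrogen at C5. There is no stereocentre and no alkene geometry to set, so the difficulty is regiochemical. Ring B C3 and C5 are equivalent until the prenyl group arrives, and three phenoxide oxygens compete with them, so prenylation of the finished ring cannot be steered to one carbon. Each prenyl group lies ortho to a free phenol, and acid closes such pairs to 2,2-dimethylchromans. This rules out Lewis-acid acylations and acidic or hydrogenolytic deprotections late in a route. The polyphenolate is also air sensitive in base.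

The feature the route uses: ring B C2, C3, C4, C5, C6 and C1 plus the ketone carbon form an unbroken seven-carbon chain with oxygen on every second carbon. This is a 3,5,7-trioxoheptanoate folded by a Claisen condensation, with the prenyl group on chain C2.

## Retrosynthetic reasoning

**12 to 11 (ring B C1–C2 bond).** Cutting this bond unrolls ring B into the open-chain ester 11. Chain C1 (ester) is ring B C2, chain C2 (prenyl-bearing) is ring B C3, chain C3, C4 and C5 are ring B C4, C5 and C6, chain C6 is ring B C1, and chain C7 is the ketone carbon. This cut turns the mono-prenylation of a symmetric triphenol into the alkylation of a single carbon, done before the ring exists. The forward step must close chain C6 onto C1 (Claisen mode) and not chain C2 onto C7 (aldol mode). The prenyl group on C2 makes the aldol mode a dead end, because its product could not aromatise.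

**11 to 10 to 9 (masking the chain).** The chain is stored as a 4-hydroxy-2-pyrone, in which chain C1 is the lactone carbonyl and chain C5 carries the ring oxygen. The pyrone masks three of the four carbonyl groups and is stable to handle, and an alkoxide should open it in the flask. The ring A phenol is carried in 9 as a silyl ether that the same alkoxide removes, so no acid deprotection is needed.

**9 to 8 to 3 + 7 (chain C6–C7 bond).** The bond between the pyrone 6-methylene and the ring A carbonyl carbon is made as an aldol addition of the dianion of pyrone 3 to aldehyde 7, followed by oxidation of carbinol 8. An aldehyde is preferred to an ester. The CH2 of the ring A prenyl group is benzylic, allylic and ortho to the carbonyl, and a slow acylation would let the basic dianion remove that proton. Addition to an aldehyde is faster than the proton transfer. The price is one oxidation step.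

**3 to 1 + 2 (pyrone C3–prenyl bond).** C3 of 1 is its only nucleophilic carbon, between the lactone carbonyl and the enol. Allyl-palladium chemistry delivers the prenyl group there as the thermodynamic C-alkylation product.

**7 to 5 + 6, and 5 to 4 (ring A C2–prenyl bond).** The bromine of commercial 4 already marks the carbon between formyl and hydroxyl. The 1,2,3 pattern of ring A is bought, and the bromine is exchanged for prenyl by cross-coupling after silylation.

## Alternatives that were turned down

**Alternative 1:** the textbook route cuts the bond between the ketone carbon and ring B C1. The forward key step is a Friedel–Crafts or Hoesch acylation of phloroglucinol A1 with nitrile A2 (or the matching acyl halide) to benzophenone A3, followed by C-prenylation of ring B.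
- The acylation needs strong Lewis or Brønsted acid, which would close the ortho-prenylphenol of A2 to a chroman or add HX to its alkene.
- Ether protection that survives the acid would need a deprotection the prenyl groups do not survive.
- The last step, prenylation of the trianion of A3, has no handle to separate O- from C-attack, one C-prenyl from two, or aromatic from geminal alkylation.
- The disconnection leaves both regiochemical problems of the target unsolved.

**Alternative 2:** cut both aryl–prenyl bonds at once. The forward key step is a double aromatic Claisen rearrangement of bis(1,1-dimethylallyl) ether A4, moving one allyl unit from ring B O4 to C3 and the other from ring A O3 to C2.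
- The ring B half is sound, because C3 and C5 are equivalent.
- Ring A has two free ortho positions, and nothing in A4 forces the shift to the crowded C2 rather than C4, which gives isomer A5.
- Making A4 needs selective tertiary etherification of two of four phenols, each by propargylation and semi-hydrogenation.
- Tertiary allyl aryl ethers ionise easily. The route is longer and ends in a separation of regioisomers.

**Alternative 3:** build ring A by benzannulation. The forward key step is a Diels–Alder reaction of 3-hydroxy-2-pyrone A6 with ynone A7, followed by loss of carbon dioxide.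
- The oxygen donor at pyrone C3 makes C6 the nucleophilic diene terminus, which bonds to the beta carbon of the ynone.
- The acyl-bearing alkyne carbon therefore ends next to the oxygenated carbon, and the expected product is the 2-hydroxy-6-prenylbenzoyl isomer A8, not the 3-hydroxy-2-prenyl pattern.
- Reversing this needs a tether and more steps.
- Ring B of A7, with its prenyl group and three acetal-protected phenols, would still come from the chemistry of Alternative 1 and need a closing acid deprotection.

Key step: step 6

## Route

Step 1
Reactants: 1 4-hydroxy-6-methyl-2H-pyran-2-one (triacetic acid lactone); 2 3-methylbut-2-en-1-ol (prenyl alcohol)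
Product: 3 4-hydroxy-6-methyl-3-(3-methylbut-2-en-1-yl)-2H-pyran-2-one
Conditions: Pd(PPh3)4 (5 mol%), 1 (1.3 equiv), THF, 65 °C, Ar
Reagents that add atoms: none
Why: Tsuji–Trost allylation of a strongly acidic carbon pronucleophile with the free allylic alcohol: the pyrone (pKa about 5) activates the hydroxyl so that zerovalent palladium ionises it, and the soft C3 carbon attacks the unsubstituted terminus of the 1,1-dimethylallyl palladium cation to give the linear prenyl group. O-Allylation is reversible under the same catalyst, and the excess of 1 should hold back a second allylation at C3.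

Step 2
Reactants: 4 2-bromo-3-hydroxybenzaldehyde
Product: 5 2-bromo-3-[(tert-butyldimethylsilyl)oxy]benzaldehyde
Conditions: TBSCl, imidazole, DMF, 0 °C to rt
Reagents that add atoms: tert-butyldimethylsilyl chloride, CC(C)(C)[Si](C)(C)Cl
Why: Standard silylation of a phenol. The silyl ether should withstand the coupling, the dianion and the oxidant, and the alkoxide of step 6 removes it, so no acid deprotection is applied to a prenylated phenol.

Step 3
Reactants: 5 2-bromo-3-[(tert-butyldimethylsilyl)oxy]benzaldehyde; 6 tributyl(3-methylbut-2-en-1-yl)stannane
Product: 7 3-[(tert-butyldimethylsilyl)oxy]-2-(3-methylbut-2-en-1-yl)benzaldehyde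
Conditions: Pd(PPh3)4 (5 mol%), CuI (10 mol%), DMF, 80 °C, Ar
Reagents that add atoms: none
Why: Stille coupling: zerovalent palladium inserts into the C–Br bond activated by the ortho formyl group, the allyl unit passes from tin to palladium (CuI helps at the hindered centre), and reductive elimination from the primary end of the allyl ligand gives the linear prenyl arene, the crowded aryl group disfavouring the tertiary terminus. No Lewis acid is present, so the stannane should not add to the aldehyde.

Step 4
Reactants: 3 4-hydroxy-6-methyl-3-(3-methylbut-2-en-1-yl)-2H-pyran-2-one; 7 3-[(tert-butyldimethylsilyl)oxy]-2-(3-methylbut-2-en-1-yl)benzaldehyde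
Product: 8 6-{2-[3-(tert-butyldimethylsilyloxy)-2-(3-methylbut-2-en-1-yl)phenyl]-2-hydroxyethyl}-4-hydroxy-3-(3-methylbut-2-en-1-yl)-2H-pyran-2-one (racemic)
Conditions: 3 (1.2 equiv), LiN(i-Pr)2 (2.5 equiv), THF–DMPU, −78 to −20 °C; 7, −78 °C; AcOH, −78 °C
Reagents that add atoms: none
Why: Aldol addition of a 4-hydroxy-6-methyl-2-pyrone dianion: the first equivalent of base removes the 4-OH proton and the second the 6-methyl proton, and the terminal carbanion adds to the aldehyde faster than it can abstract the benzylic-allylic protons of the ring A prenyl group. The carbinol centre forms racemic and is removed in step 5, and the cold acetic acid quench avoids dehydration to a styrylpyrone.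

Step 5
Reactants: 8 6-{2-[3-(tert-butyldimethylsilyloxy)-2-(3-methylbut-2-en-1-yl)phenyl]-2-hydroxyethyl}-4-hydroxy-3-(3-methylbut-2-en-1-yl)-2H-pyran-2-one
Product: 9 6-{2-[3-(tert-butyldimethylsilyloxy)-2-(3-methylbut-2-en-1-yl)phenyl]-2-oxoethyl}-4-hydroxy-3-(3-methylbut-2-en-1-yl)-2H-pyran-2-one
Conditions: Dess–Martin periodinane (1.1 equiv), CH2Cl2, 0 °C to rt
Reagents that add atoms: none
Why: Dess–Martin oxidation of a secondary benzylic alcohol to the aryl ketone under near-neutral conditions that should leave the trisubstituted alkenes, the silyl ether and the pyrone untouched. Pyrone C3, the usual site of oxidative attack in 4-hydroxypyrones, is blocked by its prenyl group, and one equivalent of oxidant limits attack on the new active methylene.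

Step 6
Reactants: 9 6-{2-[3-(tert-butyldimethylsilyloxy)-2-(3-methylbut-2-en-1-yl)phenyl]-2-oxoethyl}-4-hydroxy-3-(3-methylbut-2-en-1-yl)-2H-pyran-2-one
Product: 12 [3-hydroxy-2-(3-methylbut-2-en-1-yl)phenyl][2,4,6-trihydroxy-3-(3-methylbut-2-en-1-yl)phenyl]methanone (cudraphenone D), via desilylated pyrone 10 (not isolated), via open-chain triketo ester 11 (not isolated)
Conditions: KOMe (10 equiv), dry degassed MeOH, Ar, 25 to 65 °C; then 1 M HCl, 0 °C, to pH 4
Reagents that add atoms: potassium methoxide, C[O-].[K+] (its methoxy group is carried only by intermediate 11 and leaves again as methanol; no atom of it remains in 12)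
Why: This is the base-induced ring transformation of a 4-hydroxy-6-(2-oxoalkyl)-2-pyrone into an acylphloroglucinol, the Claisen mode of biogenetic-type polyketide folding, which is the closest known reaction type. Methoxide first cleaves the aryl silyl ether to give 10, then adds to the lactone carbonyl (pyrone C2), and the ring opens between C2 and O1 to the methyl 3,5,7-trioxoheptanoate 11, present as its polyenolate. The carbanion at chain C6, flanked by the C5 and C7 carbonyls, attacks the ester carbon C1 in a 6-exo-trig Dieckmann-type closure, methoxide leaves, and the cyclohexane-1,3,5-trione tautomerises to ring B, so that the ring B C1–C2 bond is the only C–C bond formed. The step needs Claisen closure (C6 to C1) to win over aldol closure (C2 to C7) and over re-lactonisation: the prenyl group on chain C2 means an aldol adduct would hold a quaternary carbon and could not aromatise, so it stays reversible, the ortho prenyl group of ring A shields C7, and potassium in methanol does not chelate the chain as magnesium does in the aldol mode. Aromatisation to the phloroglucinol polyanion is irreversible and should drain all these equilibria, the pyrone included. The prenyl group arrives at ring B C3 because it was chain C2, so no phenol is ever prenylated. No stereocentre is formed, and the racemic C2 centre of 11 becomes sp2. Air is excluded because the polyphenolate oxidises, and the acidification is kept cold and stops at pH 4 so that neither ortho-prenylphenol closes to a chroman.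

## Compound list

1 | 4-hydroxy-6-methyl-2H-pyran-2-one (triacetic acid lactone) | CC1=CC(O)=CC(=O)O1 | starting material
2 | 3-methylbut-2-en-1-ol | CC(C)=CCO | starting material
3 | 4-hydroxy-6-methyl-3-(3-methylbut-2-en-1-yl)-2H-pyran-2-one | CC1=CC(O)=C(CC=C(C)C)C(=O)O1 | intermediate
4 | 2-bromo-3-hydroxybenzaldehyde | O=Cc1cccc(O)c1Br | starting material
5 | 2-bromo-3-[(tert-butyldimethylsilyl)oxy]benzaldehyde | O=Cc1cccc(O[Si](C)(C)C(C)(C)C)c1Br | intermediate
6 | tributyl(3-methylbut-2-en-1-yl)stannane | CCCC[Sn](CCCC)(CCCC)CC=C(C)C | starting material
7 | 3-[(tert-butyldimethylsilyl)oxy]-2-(3-methylbut-2-en-1-yl)benzaldehyde | CC(C)=CCc1c(C=O)cccc1O[Si](C)(C)C(C)(C)C | intermediate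
8 | 6-{2-[3-(tert-butyldimethylsilyloxy)-2-(3-methylbut-2-en-1-yl)phenyl]-2-hydroxyethyl}-4-hydroxy-3-(3-methylbut-2-en-1-yl)-2H-pyran-2-one (racemic) | CC(C)=CCc1c(cccc1O[Si](C)(C)C(C)(C)C)C(O)CC1=CC(O)=C(CC=C(C)C)C(=O)O1 | intermediate
9 | 6-{2-[3-(tert-butyldimethylsilyloxy)-2-(3-methylbut-2-en-1-yl)phenyl]-2-oxoethyl}-4-hydroxy-3-(3-methylbut-2-en-1-yl)-2H-pyran-2-one | CC(C)=CCc1c(cccc1O[Si](C)(C)C(C)(C)C)C(=O)CC1=CC(O)=C(CC=C(C)C)C(=O)O1 | intermediate
10 | 4-hydroxy-6-{2-[3-hydroxy-2-(3-methylbut-2-en-1-yl)phenyl]-2-oxoethyl}-3-(3-methylbut-2-en-1-yl)-2H-pyran-2-one (not isolated) | CC(C)=CCc1c(O)cccc1C(=O)CC1=CC(O)=C(CC=C(C)C)C(=O)O1 | intermediate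
11 | methyl 7-[3-hydroxy-2-(3-methylbut-2-en-1-yl)phenyl]-2-(3-methylbut-2-en-1-yl)-3,5,7-trioxoheptanoate (racemic at C2, not isolated) | COC(=O)C(CC=C(C)C)C(=O)CC(=O)CC(=O)c1cccc(O)c1CC=C(C)C | intermediate
12 | [3-hydroxy-2-(3-methylbut-2-en-1-yl)phenyl][2,4,6-trihydroxy-3-(3-methylbut-2-en-1-yl)phenyl]methanone (cudraphenone D) | CC(C)=CCc1c(O)cccc1C(=O)c1c(O)cc(O)c(CC=C(C)C)c1O | target

## Step count and risk

Total step count: 6. Longest linear sequence: 5 steps (4 to 5 to 7 to 8 to 9 to 12, steps 2 to 6). The second branch (1 to 3, step 1) joins at step 4.

**Step 6 (key step).** The most likely failure is slow addition of methoxide to the lactone carbonyl, because in base the pyrone is a delocalised dianion. On forcing, methoxide may cleave the chain by retro-Claisen reaction, and traces of water may open the ring to a carboxylate that decarboxylates. The fallback separates ring opening from folding. It sets out from 3 and 7 and comes back to the route at 11.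
- Pyrone 3, only a monoanion in base, is opened with Mg(OMe)2 in methanol at reflux to methyl 3,5-dioxo-2-(3-methylbut-2-en-1-yl)hexanoate F1.
- Its trianion (LiN(i-Pr)2, 3 equiv, THF, −78 to 0 °C) is added at the terminal methyl carbon to aldehyde 7, giving methyl 7-{3-[(tert-butyldimethylsilyl)oxy]-2-(3-methylbut-2-en-1-yl)phenyl}-7-hydroxy-2-(3-methylbut-2-en-1-yl)-3,5-dioxoheptanoate F2.
- Dess–Martin oxidation gives methyl 7-{3-[(tert-butyldimethylsilyl)oxy]-2-(3-methylbut-2-en-1-yl)phenyl}-2-(3-methylbut-2-en-1-yl)-3,5,7-trioxoheptanoate F3.
- KOMe in methanol at room temperature desilylates F3 to 11, which closes to 12 as in step 6 without any lactone opening.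

**Step 4.** The likely failures are loss of water from the aldol to a conjugated styrylpyrone during quench or isolation, retro-aldol on warming, and incomplete second deprotonation because the dilithio species aggregates. The fallback replaces aldol plus oxidation by a direct acylation. It sets out from 7 (with 3) and comes back at 9, so step 5 is no longer needed.
- Pinnick oxidation of 7 (NaClO2, NaH2PO4, excess 2-methylbut-2-ene, t-BuOH–water) gives 3-[(tert-butyldimethylsilyl)oxy]-2-(3-methylbut-2-en-1-yl)benzoic acid F4.
- 1,1'-Carbonyldiimidazole converts F4 to the acyl imidazole {3-[(tert-butyldimethylsilyl)oxy]-2-(3-methylbut-2-en-1-yl)phenyl}(1H-imidazol-1-yl)methanone F5.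
- The dianion of 3 (2.2 equiv, THF, −78 °C) is acylated by F5 at its 6-methyl carbon to give 9.

**Step 1.** The likely failures are a second allylation at C3, giving a 3,3-diprenyl pyran-2,4-dione, attack at the substituted allyl terminus, and sluggish ionisation of the alcohol. The fallback builds the prenylated pyrone from open-chain pieces. It sets out from commercial ethyl acetoacetate and 1-bromo-3-methylbut-2-ene in place of 1 and 2, and comes back at 3.
- Alkylation (NaOEt, EtOH) gives ethyl 2-acetyl-5-methylhex-4-enoate F6.
- The dianion of F6 (NaH, then n-BuLi, THF, 0 °C) is acetylated at the terminal carbon with N-methoxy-N-methylacetamide to give ethyl 2-(3-methylbut-2-en-1-yl)-3,5-dioxohexanoate F7.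
- DBU in toluene at reflux lactonises F7 to 3 with loss of ethanol.

**Step 3.** The likely failures are allyl transposition (coupling through the tertiary terminus to a 1,1-dimethylallyl arene), slow transmetalation at the doubly ortho-substituted palladium centre with competing protodebromination, and addition of the stannane to the formyl group. The fallback installs an allyl group, which has no regiochemical ambiguity, and then builds the prenyl terminus. It sets out from 5 and comes back at 7.
- Stille coupling of 5 with allyltributylstannane (Pd(PPh3)4, DMF, 80 °C) gives 3-[(tert-butyldimethylsilyl)oxy]-2-(prop-2-en-1-yl)benzaldehyde F8.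
- Cross-metathesis of F8 with excess 2-methylbut-2-ene (second-generation Grubbs catalyst, CH2Cl2, 40 °C) gives 7.

## Further compounds

F1 | step 6 | methyl 3,5-dioxo-2-(3-methylbut-2-en-1-yl)hexanoate | COC(=O)C(CC=C(C)C)C(=O)CC(C)=O
F2 | step 6 | methyl 7-{3-[(tert-butyldimethylsilyl)oxy]-2-(3-methylbut-2-en-1-yl)phenyl}-7-hydroxy-2-(3-methylbut-2-en-1-yl)-3,5-dioxoheptanoate (mixture of diastereomers) | COC(=O)C(CC=C(C)C)C(=O)CC(=O)CC(O)c1cccc(O[Si](C)(C)C(C)(C)C)c1CC=C(C)C
F3 | step 6 | methyl 7-{3-[(tert-butyldimethylsilyl)oxy]-2-(3-methylbut-2-en-1-yl)phenyl}-2-(3-methylbut-2-en-1-yl)-3,5,7-trioxoheptanoate | COC(=O)C(CC=C(C)C)C(=O)CC(=O)CC(=O)c1cccc(O[Si](C)(C)C(C)(C)C)c1CC=C(C)C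
F4 | step 4 | 3-[(tert-butyldimethylsilyl)oxy]-2-(3-methylbut-2-en-1-yl)benzoic acid | CC(C)=CCc1c(C(=O)O)cccc1O[Si](C)(C)C(C)(C)C
F5 | step 4 | {3-[(tert-butyldimethylsilyl)oxy]-2-(3-methylbut-2-en-1-yl)phenyl}(1H-imidazol-1-yl)methanone | CC(C)=CCc1c(C(=O)n2ccnc2)cccc1O[Si](C)(C)C(C)(C)C
F6 | step 1 | ethyl 2-acetyl-5-methylhex-4-enoate | CCOC(=O)C(CC=C(C)C)C(C)=O
F7 | step 1 | ethyl 2-(3-methylbut-2-en-1-yl)-3,5-dioxohexanoate | CCOC(=O)C(CC=C(C)C)C(=O)CC(C)=O
F8 | step 3 | 3-[(tert-butyldimethylsilyl)oxy]-2-(prop-2-en-1-yl)benzaldehyde | C=CCc1c(C=O)cccc1O[Si](C)(C)C(C)(C)C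
A1 | alternative 1 | benzene-1,3,5-triol (phloroglucinol) | Oc1cc(O)cc(O)c1
A2 | alternative 1 | 3-hydroxy-2-(3-methylbut-2-en-1-yl)benzonitrile | CC(C)=CCc1c(O)cccc1C#N
A3 | alternative 1 | [3-hydroxy-2-(3-methylbut-2-en-1-yl)phenyl](2,4,6-trihydroxyphenyl)methanone | CC(C)=CCc1c(O)cccc1C(=O)c1c(O)cc(O)cc1O
A4 | alternative 2 | [2,6-dihydroxy-4-(2-methylbut-3-en-2-yloxy)phenyl][3-(2-methylbut-3-en-2-yloxy)phenyl]methanone | C=CC(C)(C)Oc1cccc(c1)C(=O)c1c(O)cc(OC(C)(C)C=C)cc1O
A5 | alternative 2 | [3-hydroxy-4-(3-methylbut-2-en-1-yl)phenyl][2,4,6-trihydroxy-3-(3-methylbut-2-en-1-yl)phenyl]methanone | CC(C)=CCc1ccc(cc1O)C(=O)c1c(O)cc(O)c(CC=C(C)C)c1O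
A6 | alternative 3 | 3-hydroxy-2H-pyran-2-one | O=C1OC=CC=C1O
A7 | alternative 3 | 6-methyl-1-[2,4,6-tris(methoxymethoxy)-3-(3-methylbut-2-en-1-yl)phenyl]hept-5-en-2-yn-1-one | CC(C)=CCC#CC(=O)c1c(OCOC)cc(OCOC)c(CC=C(C)C)c1OCOC
A8 | alternative 3 | [2-hydroxy-6-(3-methylbut-2-en-1-yl)phenyl][2,4,6-tris(methoxymethoxy)-3-(3-methylbut-2-en-1-yl)phenyl]methanone | CC(C)=CCc1cccc(O)c1C(=O)c1c(OCOC)cc(OCOC)c(CC=C(C)C)c1OCOC
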